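**Strategy.** The route rests on disconnecting C4–C4a of the lower (epiafzelechin) pyran ring (O1, C2, C3, C4, C4a, C8a). Before that bond exists, the phloroglucinol ring is locally symmetric about the axis through C6 (which carries the upper flavan) and C8a–O1, so C4a and C8 are equivalent and only the 4→6-linked skeleton can arise. The key step, a Lewis-acid-catalysed 6-endo Friedel–Crafts epoxy–arene cyclisation, forms C4–C4a, closes this pyran as the last ring and unveils the 3-OH with C2 and C3 already fixed. Its precursor is the aryl ether of the 2,4-cis-4-arylflavan phenol with an (R)-aryl[(R)-oxiranyl]methyl group, made by Mitsunobu inversion of a Sharpless-resolved epoxy alcohol.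

Key step: step 10

Assumption: the Pd/t-BuPyOx conjugate addition is taken to show on chromones the same facial preference as on cyclic enones ((S)-ligand giving (R)-products), so (R)-t-BuPyOx is written for the 2S flavanone; should the sense be the reverse, the other ligand antipode is used.

Step 1
Reactants: 1 7-hydroxy-4H-chromen-4-one
Product: 2 7-(benzyloxy)-4H-chromen-4-one
Conditions: BnBr, K2CO3, DMF, rt
Reagents that add atoms: benzyl bromide, BrCc1ccccc1
Why: Williamson ether synthesis, in which the acidic 7-OH is deprotonated by carbonate and O-benzylated by SN2, with no stereocentre involved.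

Step 2
Reactants: 2 7-(benzyloxy)-4H-chromen-4-one; 3 [4-(benzyloxy)phenyl]boronic acid
Product: 4 (2S)-7-(benzyloxy)-2-[4-(benzyloxy)phenyl]-2,3-dihydro-4H-chromen-4-one
Conditions: Pd(OCOCF3)2 (5 mol %), (R)-t-BuPyOx (6 mol %), NH4PF6 (30 mol %), H2O (5 equiv), ClCH2CH2Cl, 60 °C
Reagents that add atoms: none
Why: Pd(II)/pyridine-oxazoline-catalysed asymmetric conjugate addition of an arylboronic acid to a chromone (transmetalation, enantio-determining carbopalladation of C2=C3, protonolysis of the Pd enolate by water), in which the chiral ligand selects the enone face and sets C2 as S.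

Step 3
Reactants: 5 3,5-bis(benzyloxy)phenol
Product: 6 [3,5-bis(benzyloxy)phenoxy]tri(propan-2-yl)silane
Conditions: TIPSCl, imidazole, DMF, rt
Reagents that add atoms: triisopropylsilyl chloride, CC(C)[Si](Cl)(C(C)C)C(C)C
Why: Silylation of the only free phenol (the future O1) with a bulky TIPS group, which differentiates it from the two benzyl-protected oxygens and shields its own ortho positions from metalation.

Step 4
Reactants: 6 [3,5-bis(benzyloxy)phenoxy]tri(propan-2-yl)silane; 4 (2S)-7-(benzyloxy)-2-[4-(benzyloxy)phenyl]-2,3-dihydro-4H-chromen-4-one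
Product: 8 (2S)-7-(benzyloxy)-2-[4-(benzyloxy)phenyl]-4-{2,6-bis(benzyloxy)-4-[(triisopropylsilyl)oxy]phenyl}-3,4-dihydro-2H-chromen-4-ol (C4 epimers), via aryllithium 7 (not isolated)
Conditions: 6, n-BuLi, THF, 0 °C; then 4 premixed with LaCl3·2LiCl, THF, −78 → −20 °C; H2O
Reagents that add atoms: none
Why: Directed ortho-metalation between the two benzyloxy groups gives aryllithium 7, which adds 1,2 to the La(III)-activated and thereby less enolisable ketone, and the C4 configuration is of no consequence because this centre is planarised in step 5.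

Step 5
Reactants: 8 (2S)-4-aryl-chroman-4-ol (C4 epimers)
Product: 9 {3,5-bis(benzyloxy)-4-[(2S,4S)-7-(benzyloxy)-2-[4-(benzyloxy)phenyl]-3,4-dihydro-2H-chromen-4-yl]phenoxy}tri(propan-2-yl)silane (2,4-cis)
Conditions: Et3SiH, CF3CO2H, CH2Cl2, −40 → 0 °C
Reagents that add atoms: none
Why: Ionic hydrogenation, in which TFA ionises the bis-benzylic carbinol to a diarylmethyl cation and Et3SiH delivers hydride pseudo-axially to the face syn to the axial C2–H of the half-chair (2-aryl equatorial), placing the 4-aryl group cis to the 2-aryl group and setting C4 as S.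

Step 6
Reactants: 9 TIPS-protected (2S,4S)-4-arylflavan
Product: 10 3,5-bis(benzyloxy)-4-[(2S,4S)-7-(benzyloxy)-2-[4-(benzyloxy)phenyl]-3,4-dihydro-2H-chromen-4-yl]phenol
Conditions: TBAF, AcOH, THF, 0 °C
Reagents that add atoms: none
Why: Fluoride-mediated cleavage of the aryl silyl ether, buffered with acetic acid so that the electron-rich phenol is not kept as its oxidisable phenoxide, with both stereocentres untouched.

Step 7
Reactants: 11 4-(benzyloxy)benzaldehyde
Product: 12 rac-1-[4-(benzyloxy)phenyl]prop-2-en-1-ol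
Conditions: CH2=CHMgBr, THF, −78 → 0 °C; H2O
Reagents that add atoms: vinylmagnesium bromide, C=C[Mg]Br
Why: Grignard 1,2-addition of vinylmagnesium bromide to the aromatic aldehyde, giving the racemic allylic alcohol that is resolved in step 8.

Step 8
Reactants: 12 rac-1-[4-(benzyloxy)phenyl]prop-2-en-1-ol
Product: 13 (S)-[4-(benzyloxy)phenyl][(2R)-oxiran-2-yl]methanol (erythro)
Conditions: Ti(OiPr)4 (0.2 equiv), L-(+)-DIPT (0.24 equiv), t-BuOOH (0.5 equiv), 4 Å MS, CH2Cl2, −20 °C
Reagents that add atoms: tert-butyl hydroperoxide, CC(C)(C)OO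
Why: Sharpless kinetic resolution by asymmetric epoxidation, in which the L-(+)-tartrate–titanium catalyst epoxidises the (R)-alcohol much faster than the (S)-alcohol and with erythro selectivity, so the catalyst sets the new epoxide centre as R next to the carbinol centre (labelled S in the product only because the CIP priorities change).

Step 9
Reactants: 10 3,5-bis(benzyloxy)-4-[(2S,4S)-flavan-4-yl]phenol; 13 (S)-[4-(benzyloxy)phenyl][(2R)-oxiran-2-yl]methanol
Product: 14 (2R)-2-[(R)-[4-(benzyloxy)phenyl]{3,5-bis(benzyloxy)-4-[(2S,4S)-7-(benzyloxy)-2-[4-(benzyloxy)phenyl]-3,4-dihydro-2H-chromen-4-yl]phenoxy}methyl]oxirane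
Conditions: PPh3, DIAD, toluene, 0 °C → rt
Reagents that add atoms: none
Why: Mitsunobu etherification, in which the phenol displaces the oxyphosphonium group by SN2 with inversion and so converts the S carbinol centre into the R-configured future C2, the adjacent electron-withdrawing epoxide disfavouring competing ionisation.

Step 10
Reactants: 14 epoxy aryl ether
Product: 15 (2R,3R)-5,7-bis(benzyloxy)-2-[4-(benzyloxy)phenyl]-6-[(2S,4S)-7-(benzyloxy)-2-[4-(benzyloxy)phenyl]-3,4-dihydro-2H-chromen-4-yl]-3,4-dihydro-2H-chromen-3-ol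
Conditions: AuCl3 (5 mol %), AgOTf (15 mol %), CH2Cl2, 0 °C → rt
Reagents that add atoms: none
Why: The Lewis acid activates the terminal epoxide and one of the two equivalent D-ring carbons ortho to O1 attacks the CH2 terminus from the back side, after which the Wheland intermediate rearomatises and the alkoxide is protonated to the 3-OH (intramolecular Friedel–Crafts epoxy–arene cycloalkylation, the closest known type being the cyclisation of aryl glycidyl ethers to chroman-3-ols). The pyran ring is closed by C4–C4a bond formation in the 6-endo-tet mode with respect to the epoxide. No new stereocentre is created: C3 keeps its C–O bond and hence its R configuration, and C2, set in step 9, is not touched, so the 2,3-cis (2R,3R) relationship is carried over intact. The step needs 6-endo over 5-exo opening, which the unhindered primary terminus and the inductive deactivation of the internal carbon by the neighbouring aryloxy-bearing carbon should secure. It needs no regiocontrol on the arene, because C6 is blocked by the upper flavan and the two open positions are constitutionally equivalent, so either closure gives the 4→6 product. Ionisation of the benzylic C2–O1 ether is held back by the electron-withdrawing epoxide next to C2 and by the low catalyst loading and temperature.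

Step 11
Reactants: 15 penta-O-benzyl biflavan
Product: 16 (2R,3R)-2-(4-hydroxyphenyl)-6-[(2S,4S)-7-hydroxy-2-(4-hydroxyphenyl)-3,4-dihydro-2H-chromen-4-yl]-3,4-dihydro-2H-chromene-3,5,7-triol (CNP0167324.1)
Conditions: H2 (1 atm), Pd(OH)2/C, THF–MeOH, rt
Reagents that add atoms: none
Why: Hydrogenolysis of the five aryl benzyl ethers over Pearlman's catalyst under neutral conditions, which should leave the flavan C–O bonds and all four stereocentres untouched.

**Compound list**

1 | 7-hydroxy-4H-chromen-4-one | O=c1ccoc2cc(O)ccc12 | starting material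
2 | 7-(benzyloxy)-4H-chromen-4-one | O=c1ccoc2cc(OCc3ccccc3)ccc12 | intermediate
3 | [4-(benzyloxy)phenyl]boronic acid | OB(O)c1ccc(OCc2ccccc2)cc1 | starting material
4 | (2S)-7-(benzyloxy)-2-[4-(benzyloxy)phenyl]-2,3-dihydro-4H-chromen-4-one | C(c1ccccc1)Oc1ccc([C@@H]2CC(=O)c3ccc(OCc4ccccc4)cc3O2)cc1 | intermediate
5 | 3,5-bis(benzyloxy)phenol | Oc1cc(OCc2ccccc2)cc(OCc2ccccc2)c1 | starting material
6 | [3,5-bis(benzyloxy)phenoxy]tri(propan-2-yl)silane | CC(C)[Si](Oc1cc(OCc2ccccc2)cc(OCc2ccccc2)c1)(C(C)C)C(C)C | intermediate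
7 | {2,6-bis(benzyloxy)-4-[(triisopropylsilyl)oxy]phenyl}lithium | [Li]c1c(OCc2ccccc2)cc(O[Si](C(C)C)(C(C)C)C(C)C)cc1OCc1ccccc1 | intermediate (not isolated)
8 | (2S)-7-(benzyloxy)-2-[4-(benzyloxy)phenyl]-4-{2,6-bis(benzyloxy)-4-[(triisopropylsilyl)oxy]phenyl}-3,4-dihydro-2H-chromen-4-ol, C4 epimers | C(c1ccccc1)Oc1ccc([C@@H]2CC(O)(c3c(OCc4ccccc4)cc(O[Si](C(C)C)(C(C)C)C(C)C)cc3OCc3ccccc3)c3ccc(OCc4ccccc4)cc3O2)cc1 | intermediate
9 | {3,5-bis(benzyloxy)-4-[(2S,4S)-7-(benzyloxy)-2-[4-(benzyloxy)phenyl]-3,4-dihydro-2H-chromen-4-yl]phenoxy}tri(propan-2-yl)silane, 2,4-cis | C(c1ccccc1)Oc1ccc([C@@H]2C[C@H](c3c(OCc4ccccc4)cc(O[Si](C(C)C)(C(C)C)C(C)C)cc3OCc3ccccc3)c3ccc(OCc4ccccc4)cc3O2)cc1 | intermediate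
10 | 3,5-bis(benzyloxy)-4-[(2S,4S)-7-(benzyloxy)-2-[4-(benzyloxy)phenyl]-3,4-dihydro-2H-chromen-4-yl]phenol | C(c1ccccc1)Oc1ccc([C@@H]2C[C@H](c3c(OCc4ccccc4)cc(O)cc3OCc3ccccc3)c3ccc(OCc4ccccc4)cc3O2)cc1 | intermediate
11 | 4-(benzyloxy)benzaldehyde | O=Cc1ccc(OCc2ccccc2)cc1 | starting material
12 | rac-1-[4-(benzyloxy)phenyl]prop-2-en-1-ol | OC(C=C)c1ccc(OCc2ccccc2)cc1 | intermediate
13 | (S)-[4-(benzyloxy)phenyl][(2R)-oxiran-2-yl]methanol | O[C@@H](c1ccc(OCc2ccccc2)cc1)[C@H]1CO1 | intermediate
14 | (2R)-2-[(R)-[4-(benzyloxy)phenyl]{3,5-bis(benzyloxy)-4-[(2S,4S)-7-(benzyloxy)-2-[4-(benzyloxy)phenyl]-3,4-dihydro-2H-chromen-4-yl]phenoxy}methyl]oxirane | C(c1ccccc1)Oc1ccc([C@@H]2C[C@H](c3c(OCc4ccccc4)cc(O[C@H](c4ccc(OCc5ccccc5)cc4)[C@H]4CO4)cc3OCc3ccccc3)c3ccc(OCc4ccccc4)cc3O2)cc1 | intermediate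
15 | (2R,3R)-5,7-bis(benzyloxy)-2-[4-(benzyloxy)phenyl]-6-[(2S,4S)-7-(benzyloxy)-2-[4-(benzyloxy)phenyl]-3,4-dihydro-2H-chromen-4-yl]-3,4-dihydro-2H-chromen-3-ol | C(c1ccccc1)Oc1ccc([C@@H]2C[C@H](c3c(OCc4ccccc4)cc4c(c3OCc3ccccc3)C[C@@H](O)[C@@H](c3ccc(OCc5ccccc5)cc3)O4)c3ccc(OCc4ccccc4)cc3O2)cc1 | intermediate
16 | (2R,3R)-2-(4-hydroxyphenyl)-6-[(2S,4S)-7-hydroxy-2-(4-hydroxyphenyl)-3,4-dihydro-2H-chromen-4-yl]-3,4-dihydro-2H-chromene-3,5,7-triol | Oc1ccc([C@@H]2C[C@H](c3c(O)cc4c(c3O)C[C@@H](O)[C@@H](c3ccc(O)cc3)O4)c3ccc(O)cc3O2)cc1 | target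

**Step count.** Total: 11 steps. Longest linear sequence: 8 steps (1, 2, 4, 5, 6, 9, 10, 11).

**Steps most likely to fail**

1. Step 10 (key step). The Lewis acid may ionise the benzylic C2–O1 ether, which would scramble C2 or fragment the molecule back to the phenol. The epoxide may also rearrange to an aldehyde or open in the 5-exo mode. The fallback closes the same C4–C4a bond by an anionic instead of a cationic process; it sets out from 10 and comes back to the route at 15. Phenol 10 is mono-iodinated ortho to the hydroxyl group (NIS, CH2Cl2, −40 °C; both ortho positions are equivalent) to give 3,5-bis(benzyloxy)-4-[(2S,4S)-flavan-4-yl]-2-iodophenol F1. Mitsunobu coupling of F1 with 13 (PPh3, DIAD, toluene) gives the iodo epoxy ether F2. MgBr2·OEt2 (Et2O, 0 °C) opens the epoxide at its terminal carbon to the bromohydrin F3. Treatment of F3 with n-BuLi (2.2 equiv, THF, −78 → 0 °C) forms the alkoxide, exchanges iodine for lithium and lets the aryllithium displace the primary bromide in a Parham-type 6-exo-tet cycloalkylation, which should give 15 without any Lewis acid.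

2. Step 4. The hindered, basic aryl nucleophile may enolise the flavanone instead of adding to it, and the enolate may undergo retro-oxa-Michael ring opening, which would also erode C2. The fallback replaces 1,2-addition by cross-coupling; it sets out from 4 and 7 and comes back to the route at 9. Ketone 4 is converted under non-basic conditions (Tf2O, 2,6-di-tert-butyl-4-methylpyridine, CH2Cl2, 0 °C) into the enol triflate (2S)-7-(benzyloxy)-2-[4-(benzyloxy)phenyl]-2H-chromen-4-yl trifluoromethanesulfonate F4. Aryllithium 7 is transmetalated with ZnCl2 to the arylzinc chloride F5. Negishi coupling of F4 with F5 (Pd2(dba)3, SPhos, THF, 60 °C) gives the (2S)-4-aryl-2H-chromene F6. Ionic hydrogenation of F6 under the conditions of step 5 (protonation at C3 gives the same diarylmethyl cation) should give 9.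

3. Step 2. Carbopalladation of the electron-rich chromone by the electron-rich arylpalladium species may be slow or poorly face-selective, with protodeboronation and homocoupling competing, so that conversion or the enantiomeric purity at C2 is insufficient. Any minor enantiomer of 4 would in any case end as diastereomers of 14 and 15, which are separable. The fallback uses the chiral pool instead of asymmetric catalysis; it does not set out from a numbered compound but replaces steps 1 and 2 by commercial (2S)-liquiritigenin F7, and it comes back to the route at 4. Both phenols of F7 are benzylated under neutral Mitsunobu conditions (BnOH, PPh3, DIAD, THF, 0 °C → rt), which avoids the base that would open the flavanone to the chalcone and racemise C2.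

**Further compounds**

F1 | step 10 | 3,5-bis(benzyloxy)-4-[(2S,4S)-7-(benzyloxy)-2-[4-(benzyloxy)phenyl]-3,4-dihydro-2H-chromen-4-yl]-2-iodophenol | C(c1ccccc1)Oc1ccc([C@@H]2C[C@H](c3c(OCc4ccccc4)c(I)c(O)cc3OCc3ccccc3)c3ccc(OCc4ccccc4)cc3O2)cc1
F2 | step 10 | (2R)-2-[(R)-[4-(benzyloxy)phenyl]{3,5-bis(benzyloxy)-4-[(2S,4S)-7-(benzyloxy)-2-[4-(benzyloxy)phenyl]-3,4-dihydro-2H-chromen-4-yl]-2-iodophenoxy}methyl]oxirane | C(c1ccccc1)Oc1ccc([C@@H]2C[C@H](c3c(OCc4ccccc4)c(I)c(O[C@H](c4ccc(OCc5ccccc5)cc4)[C@H]4CO4)cc3OCc3ccccc3)c3ccc(OCc4ccccc4)cc3O2)cc1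
F3 | step 10 | (1R,2S)-1-[4-(benzyloxy)phenyl]-1-{3,5-bis(benzyloxy)-4-[(2S,4S)-7-(benzyloxy)-2-[4-(benzyloxy)phenyl]-3,4-dihydro-2H-chromen-4-yl]-2-iodophenoxy}-3-bromopropan-2-ol | C(c1ccccc1)Oc1ccc([C@@H]2C[C@H](c3c(OCc4ccccc4)c(I)c(O[C@H](c4ccc(OCc5ccccc5)cc4)[C@H](O)CBr)cc3OCc3ccccc3)c3ccc(OCc4ccccc4)cc3O2)cc1
F4 | step 4 | (2S)-7-(benzyloxy)-2-[4-(benzyloxy)phenyl]-2H-chromen-4-yl trifluoromethanesulfonate | C(c1ccccc1)Oc1ccc([C@@H]2C=C(OS(=O)(=O)C(F)(F)F)c3ccc(OCc4ccccc4)cc3O2)cc1
F5 | step 4 | {2,6-bis(benzyloxy)-4-[(triisopropylsilyl)oxy]phenyl}zinc chloride | Cl[Zn]c1c(OCc2ccccc2)cc(O[Si](C(C)C)(C(C)C)C(C)C)cc1OCc1ccccc1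
F6 | step 4 | {3,5-bis(benzyloxy)-4-[(2S)-7-(benzyloxy)-2-[4-(benzyloxy)phenyl]-2H-chromen-4-yl]phenoxy}tri(propan-2-yl)silane | C(c1ccccc1)Oc1ccc([C@@H]2C=C(c3c(OCc4ccccc4)cc(O[Si](C(C)C)(C(C)C)C(C)C)cc3OCc3ccccc3)c3ccc(OCc4ccccc4)cc3O2)cc1
F7 | step 2 | (2S)-7-hydroxy-2-(4-hydroxyphenyl)-2,3-dihydro-4H-chromen-4-one, (S)-liquiritigenin, bought and not made | Oc1ccc([C@@H]2CC(=O)c3ccc(O)cc3O2)cc1
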